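**Strategy.** The cyclopent-2-enone is opened between the enone β-carbon (the ring CH= remote from the carbonyl) and the quaternary acetoxy carbon. With the ketone carbon in the middle, the five ring carbons are a divinyl ketone in disguise, and the acetoxy carbon is the enol-acetate carbon of a 1,3-dicarbonyl unit. A catalytic enantioselective, silicon-directed Nazarov cyclisation therefore closes the ring, creates the O-substituted quaternary stereocenter with the acetate already in place, fixes the C=C position by loss of silicon and sets the pentenyl-bearing carbon by protonation, all in one operation. The precursor is an acyclic (E)-β-silylvinyl ketone carrying a (Z)-enol acetate, made in four steps from two fatty-acid derivatives.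

Key step: step 5

Assumption: compounds 1, 3 and 7 are treated as catalogue compounds, and the sense of induction of the chiral acid of step 5 must be established on this new substrate.

**Step 1**
Reactants: 1 (4Z)-hept-4-enoic acid
Product: 2 S-ethyl (4Z)-hept-4-enethioate
Conditions: EtSH, DCC, DMAP (cat.), CH2Cl2, 0 °C to rt
Reagents that add atoms: ethanethiol, CCS
Why: Steglich-type thioesterification: DCC activates the acid as its O-acylisourea and DMAP relays the acyl group to the thiol, so the thioester should form without touching the (Z)-alkene; no stereocenter is formed.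

**Step 2**
Reactants: 2 S-ethyl (4Z)-hept-4-enethioate; 3 9-tert-butoxy-9-oxononanoic acid
Product: 5 tert-butyl (12Z)-10-[(ethylsulfanyl)carbonyl]-9-oxopentadec-12-enoate, via acyl imidazolide 4 (not isolated)
Conditions: 3, CDI, THF, rt; separately 2, LiN(SiMe3)2 (2.1 equiv), THF, −78 °C; then 4, −78 to −30 °C; aq. NH4Cl
Reagents that add atoms: 1,1'-carbonyldiimidazole, O=C(n1ccnc1)n1ccnc1 (supplies the imidazolyl group of 4, which leaves again on the way to 5)
Why: Crossed Claisen condensation: the lithium enolate of thioester 2 is C-acylated by the acyl imidazolide 4, the second equivalent of base deprotonates the β-keto thioester as it forms and so drives the reaction, and the hindered tert-butyl ester is inert; the stereocenter at C10 arises as a racemate and is removed again in step 3.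

**Step 3**
Reactants: 5 tert-butyl (12Z)-10-[(ethylsulfanyl)carbonyl]-9-oxopentadec-12-enoate
Product: 6 tert-butyl (9Z,12Z)-9-acetoxy-10-[(ethylsulfanyl)carbonyl]pentadeca-9,12-dienoate
Conditions: LiN(SiMe3)2 (1.05 equiv), THF, −78 °C; then Ac2O, −78 to 0 °C
Reagents that add atoms: acetic anhydride, CC(=O)OC(C)=O
Why: O-Acylation of a chelated lithium enolate: lithium bridges the two carbonyl oxygens of the enolate of 5 in a U-shape and the fully substituted α-carbon is shielded, so the hard anhydride is expected to acetylate the ketone-derived oxygen and give the (9Z)-enol acetate with the acetoxy group cis to the thioester carbonyl.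

**Step 4**
Reactants: 6 tert-butyl (9Z,12Z)-9-acetoxy-10-[(ethylsulfanyl)carbonyl]pentadeca-9,12-dienoate; 7 (E)-trimethyl[2-(tributylstannyl)ethenyl]silane
Product: 8 tert-butyl (9Z,12E)-9-acetoxy-11-oxo-10-[(2Z)-pent-2-en-1-yl]-13-(trimethylsilyl)trideca-9,12-dienoate
Conditions: Pd2(dba)3 (cat.), tri(2-furyl)phosphine, CuOP(O)Ph2 (1.5 equiv), THF, 50 °C
Reagents that add atoms: none
Why: Liebeskind–Srogl ketone synthesis in its stannane variant: zerovalent palladium inserts into the C(acyl)–S bond while the thiophilic monovalent copper salt takes up the thiolate, and the alkenyl group is transferred from tin (not from silicon) with retention of its (E) geometry under neutral, base-free conditions that should spare the enol acetate, its (Z) geometry and the tert-butyl ester.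

**Step 5**
Reactants: 8 tert-butyl (9Z,12E)-9-acetoxy-11-oxo-10-[(2Z)-pent-2-en-1-yl]-13-(trimethylsilyl)trideca-9,12-dienoate
Product: 10 tert-butyl 8-[(1R,5S)-1-acetoxy-4-oxo-5-[(2Z)-pent-2-en-1-yl]cyclopent-2-en-1-yl]octanoate, via cyclopentadienol 9 (not isolated)
Conditions: Zn(OTf)2 (5 mol %), 6,6'-bis(2,4,6-triisopropylphenyl)-1,1'-spirobiindane-7,7'-diyl hydrogen phosphate (6 mol %, whichever enantiomer gives the 1R product), PhOH (1.2 equiv), ClCH2CH2Cl, 40 °C
Reagents that add atoms: none
Why: Proposed new method: zinc, carrying the chiral phosphate, binds the ketone oxygen of 8 and generates a 3-oxidopentadienyl cation whose five carbons are the future ring; the α-pentenyl group enforces the U-shaped conformer with the small acetoxy group inside, a thermal conrotatory 4π electrocyclisation joins the silyl-bearing terminus to the acetoxy-bearing terminus, the oxyallyl cation so formed is stabilised β to silicon and gives up Me3Si to phenol to form dienol 9, and protonation at the pentenyl-bearing carbon gives 10. The closest known reaction type is the silicon-directed Nazarov cyclisation of β-silyl divinyl ketones in its catalytic enantioselective form (zinc Lewis acid, chiral phosphoric acid, phenol); it has not been shown for a fully substituted terminus bearing an acyloxy group, which is expected to be tolerated because the oxygen lone pair is shared with the acetyl carbonyl and so does not over-stabilise the open cation. The only ring closed is the cyclopentenone, by conrotatory 4π electrocyclisation (formally a 5-endo closure that is open only to the pericyclic pathway). The quaternary acetoxy carbon (1R) is set by the catalyst, whose chiral phosphate in the contact ion pair selects one of the two conrotatory senses of the geometrically pure (9Z)-enol acetate; the pentenyl carbon (5S) is set afterwards by kinetic protonation of 9 on the face of the smaller acetoxy group, opposite the octanoate chain, which places the two carbon chains cis. The step needs positional selectivity for the double bond, secured by loss of silicon instead of a proton; it needs retention of the tertiary acetate, secured because ionisation or β-elimination would lead to an antiaromatic cyclopentadienone-type species; and it needs the absence of a 1,5-acetyl shift to the ketone oxygen, which metal coordination of that oxygen should suppress.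

**Step 6**
Reactants: 10 tert-butyl 8-[(1R,5S)-1-acetoxy-4-oxo-5-[(2Z)-pent-2-en-1-yl]cyclopent-2-en-1-yl]octanoate
Product: 11 8-[(1R,5S)-1-acetoxy-4-oxo-5-[(2Z)-pent-2-en-1-yl]cyclopent-2-en-1-yl]octanoic acid
Conditions: CF3CO2H, CH2Cl2, 0 °C
Reagents that add atoms: none
Why: Acidolysis of the tert-butyl ester by the E1 pathway: only the tert-butyl cation forms readily, whereas ionisation of the tertiary acetate would give a destabilised 4-oxocyclopentenyl cation, and the base-free medium avoids enolisation and β-elimination at the pentenyl-bearing carbon, so both stereocenters should be retained.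

**Compound list**

1 | (4Z)-hept-4-enoic acid | CC/C=C\CCC(=O)O | starting material
2 | S-ethyl (4Z)-hept-4-enethioate | CC/C=C\CCC(=O)SCC | intermediate
3 | 9-tert-butoxy-9-oxononanoic acid (mono-tert-butyl azelate) | OC(=O)CCCCCCCC(=O)OC(C)(C)C | starting material
4 | tert-butyl 9-(1H-imidazol-1-yl)-9-oxononanoate (acyl imidazolide, not isolated) | O=C(CCCCCCCC(=O)OC(C)(C)C)n1ccnc1 | intermediate
5 | tert-butyl (12Z)-10-[(ethylsulfanyl)carbonyl]-9-oxopentadec-12-enoate (racemic at C10) | CC/C=C\CC(C(=O)SCC)C(=O)CCCCCCCC(=O)OC(C)(C)C | intermediate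
6 | tert-butyl (9Z,12Z)-9-acetoxy-10-[(ethylsulfanyl)carbonyl]pentadeca-9,12-dienoate | CCSC(=O)/C(C/C=C\CC)=C(\OC(C)=O)CCCCCCCC(=O)OC(C)(C)C | intermediate
7 | (E)-trimethyl[2-(tributylstannyl)ethenyl]silane | CCCC[Sn](CCCC)(CCCC)/C=C/[Si](C)(C)C | starting material
8 | tert-butyl (9Z,12E)-9-acetoxy-11-oxo-10-[(2Z)-pent-2-en-1-yl]-13-(trimethylsilyl)trideca-9,12-dienoate | C[Si](C)(C)/C=C/C(=O)/C(C/C=C\CC)=C(\OC(C)=O)CCCCCCCC(=O)OC(C)(C)C | intermediate
9 | tert-butyl 8-[(1R)-1-acetoxy-4-hydroxy-5-[(2Z)-pent-2-en-1-yl]cyclopenta-2,4-dien-1-yl]octanoate (dienol, not isolated) | CC/C=C\CC1=C(O)C=C[C@@]1(CCCCCCCC(=O)OC(C)(C)C)OC(C)=O | intermediate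
10 | tert-butyl 8-[(1R,5S)-1-acetoxy-4-oxo-5-[(2Z)-pent-2-en-1-yl]cyclopent-2-en-1-yl]octanoate | CC/C=C\C[C@@H]1C(=O)C=C[C@@]1(CCCCCCCC(=O)OC(C)(C)C)OC(C)=O | intermediate
11 | 8-[(1R,5S)-1-acetoxy-4-oxo-5-[(2Z)-pent-2-en-1-yl]cyclopent-2-en-1-yl]octanoic acid | CC/C=C\C[C@@H]1C(=O)C=C[C@@]1(CCCCCCCC(=O)O)OC(C)=O | target

**Step count.** Total: 6 steps. Longest linear sequence: 6 steps (1 → 2 → 5 → 6 → 8 → 10 → 11).

**Steps most likely to fail**

1. Step 5 (proposed new method).
   - What may go wrong: the acetoxy-stabilised pentadienyl cation may cyclise too slowly or not at all. Enol-acetate isomerisation or 1,5-acetyl migration before ring closure would erode the enantioselectivity. Protonation of the dienol from the wrong face, or later acid-mediated epimerisation, would give the diastereomer with the two chains trans.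
   - Fallback (known chemistry, same ring bond closed): it sets out from 1 and comes back at 10. Acid 1 is coupled (DCC, DMAP) with (4R)-4-benzyl-1,3-oxazolidin-2-one to the N-acyl oxazolidinone F1. An Evans syn-aldol reaction (Bu2BOTf, iPr2NEt, then 3-[(4-methoxybenzyl)oxy]propanal) should give the (2R,3S)-aldol adduct F2, which fixes the pentenyl-bearing stereocenter. Silylation (TBSOTf, 2,6-lutidine) gives the silyl ether F3, and EtSNa displaces the auxiliary to give the thioester F4. Fukuyama coupling (PdCl2(PPh3)2) with the alkylzinc bromide F5, made from tert-butyl 8-bromooctanoate with Zn dust and LiCl, gives the ketone F6. DDQ frees the primary alcohol F7 and Dess–Martin periodinane gives the keto-aldehyde F8. The ring is then closed between the aldehyde carbon and the ketone carbon by pinacol cyclisation with SmI2 (THF, t-BuOH, −78 °C). By the established preference for a cis-diol anti to the substituent next to the ketyl, this should give the diol F9 with the tertiary hydroxyl trans to the pentenyl group. Selective mesylation of the secondary hydroxyl (MsCl, Et3N) gives the mesylate F10, and HF·pyridine gives the alcohol F11. Dess–Martin oxidation gives the keto mesylate F12, which eliminates with Et3N to the hydroxy enone F13. Acetylation of the tertiary alcohol (Ac2O, cat. Bi(OTf)3, 0 °C) returns to 10.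

2. Step 4.
   - What may go wrong: oxidative addition and transmetalation may be slow at the hindered, fully substituted acyl thioester; thiolate may add to the β-acetoxy position with loss of acetate; the stannane may be protodestannylated.
   - Fallback: it sets out from 6 and comes back at 8. Fukuyama reduction (Et3SiH, Pd/C, acetone) converts the thioester into the aldehyde F14. Nozaki–Hiyama–Kishi addition of (E)-(2-bromoethenyl)trimethylsilane (CrCl2, cat. NiCl2, DMF) gives the allylic alcohol F15. Oxidation with MnO2 gives 8.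

3. Step 3.
   - What may go wrong: C-acetylation may compete with O-acetylation, or geometric control may be lost in the acylation event.
   - Fallback: it sets out from 5 and comes back at 6. The sodium chelate of 5 (NaH, THF, 0 °C) is silylated with Me3SiCl to the (Z)-trimethylsilyl enol ether F16, whose geometry is set and checked before acylation. Acetyl fluoride with catalytic Bu4N[Ph3SiF2] then exchanges silicon for acetyl with retention and gives 6.

**Further compounds**

F1 | step 5 | (4R)-4-benzyl-3-[(4Z)-hept-4-enoyl]-1,3-oxazolidin-2-one | CC/C=C\CCC(=O)N1[C@H](Cc2ccccc2)COC1=O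
F2 | step 5 | (4R)-4-benzyl-3-[(2R,3S)-3-hydroxy-5-[(4-methoxybenzyl)oxy]-2-[(2Z)-pent-2-en-1-yl]pentanoyl]-1,3-oxazolidin-2-one | CC/C=C\C[C@H]([C@@H](O)CCOCc1ccc(OC)cc1)C(=O)N1[C@H](Cc2ccccc2)COC1=O
F3 | step 5 | (4R)-4-benzyl-3-[(2R,3S)-3-{[tert-butyl(dimethyl)silyl]oxy}-5-[(4-methoxybenzyl)oxy]-2-[(2Z)-pent-2-en-1-yl]pentanoyl]-1,3-oxazolidin-2-one | CC/C=C\C[C@H]([C@@H](O[Si](C)(C)C(C)(C)C)CCOCc1ccc(OC)cc1)C(=O)N1[C@H](Cc2ccccc2)COC1=O
F4 | step 5 | S-ethyl (2R,3S)-3-{[tert-butyl(dimethyl)silyl]oxy}-5-[(4-methoxybenzyl)oxy]-2-[(2Z)-pent-2-en-1-yl]pentanethioate | CC/C=C\C[C@H]([C@@H](O[Si](C)(C)C(C)(C)C)CCOCc1ccc(OC)cc1)C(=O)SCC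
F5 | step 5 | [8-(tert-butoxy)-8-oxooctyl]zinc bromide | CC(C)(C)OC(=O)CCCCCCC[Zn]Br
F6 | step 5 | tert-butyl (10R,11S)-11-{[tert-butyl(dimethyl)silyl]oxy}-13-[(4-methoxybenzyl)oxy]-9-oxo-10-[(2Z)-pent-2-en-1-yl]tridecanoate | CC/C=C\C[C@H]([C@@H](O[Si](C)(C)C(C)(C)C)CCOCc1ccc(OC)cc1)C(=O)CCCCCCCC(=O)OC(C)(C)C
F7 | step 5 | tert-butyl (10R,11S)-11-{[tert-butyl(dimethyl)silyl]oxy}-13-hydroxy-9-oxo-10-[(2Z)-pent-2-en-1-yl]tridecanoate | CC/C=C\C[C@H]([C@@H](O[Si](C)(C)C(C)(C)C)CCO)C(=O)CCCCCCCC(=O)OC(C)(C)C
F8 | step 5 | tert-butyl (10R,11S)-11-{[tert-butyl(dimethyl)silyl]oxy}-9,13-dioxo-10-[(2Z)-pent-2-en-1-yl]tridecanoate | CC/C=C\C[C@H]([C@@H](O[Si](C)(C)C(C)(C)C)CC=O)C(=O)CCCCCCCC(=O)OC(C)(C)C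
F9 | step 5 | tert-butyl 8-[(1S,2R,4S,5R)-4-{[tert-butyl(dimethyl)silyl]oxy}-1,2-dihydroxy-5-[(2Z)-pent-2-en-1-yl]cyclopentyl]octanoate | CC/C=C\C[C@@H]1[C@@H](O[Si](C)(C)C(C)(C)C)C[C@@H](O)[C@@]1(CCCCCCCC(=O)OC(C)(C)C)O
F10 | step 5 | tert-butyl 8-[(1S,2R,4S,5R)-4-{[tert-butyl(dimethyl)silyl]oxy}-1-hydroxy-2-[(methylsulfonyl)oxy]-5-[(2Z)-pent-2-en-1-yl]cyclopentyl]octanoate | CC/C=C\C[C@@H]1[C@@H](O[Si](C)(C)C(C)(C)C)C[C@@H](OS(C)(=O)=O)[C@@]1(CCCCCCCC(=O)OC(C)(C)C)O
F11 | step 5 | tert-butyl 8-[(1S,2R,4S,5R)-1,4-dihydroxy-2-[(methylsulfonyl)oxy]-5-[(2Z)-pent-2-en-1-yl]cyclopentyl]octanoate | CC/C=C\C[C@@H]1[C@@H](O)C[C@@H](OS(C)(=O)=O)[C@@]1(CCCCCCCC(=O)OC(C)(C)C)O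
F12 | step 5 | tert-butyl 8-[(1S,2R,5S)-1-hydroxy-2-[(methylsulfonyl)oxy]-4-oxo-5-[(2Z)-pent-2-en-1-yl]cyclopentyl]octanoate | CC/C=C\C[C@@H]1C(=O)C[C@@H](OS(C)(=O)=O)[C@@]1(CCCCCCCC(=O)OC(C)(C)C)O
F13 | step 5 | tert-butyl 8-[(1R,5S)-1-hydroxy-4-oxo-5-[(2Z)-pent-2-en-1-yl]cyclopent-2-en-1-yl]octanoate | CC/C=C\C[C@@H]1C(=O)C=C[C@@]1(CCCCCCCC(=O)OC(C)(C)C)O
F14 | step 4 | tert-butyl (9Z,12Z)-9-acetoxy-10-formylpentadeca-9,12-dienoate | O=C/C(C/C=C\CC)=C(\OC(C)=O)CCCCCCCC(=O)OC(C)(C)C
F15 | step 4 | tert-butyl (9Z,12E)-9-acetoxy-11-hydroxy-10-[(2Z)-pent-2-en-1-yl]-13-(trimethylsilyl)trideca-9,12-dienoate (racemic at C11) | C[Si](C)(C)/C=C/C(O)/C(C/C=C\CC)=C(\OC(C)=O)CCCCCCCC(=O)OC(C)(C)C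
F16 | step 3 | tert-butyl (9Z,12Z)-10-[(ethylsulfanyl)carbonyl]-9-[(trimethylsilyl)oxy]pentadeca-9,12-dienoate | CCSC(=O)/C(C/C=C\CC)=C(\O[Si](C)(C)C)CCCCCCCC(=O)OC(C)(C)C
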